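**Retrosynthetic overview**

- The target is the mono-seco acid of a C2-symmetric 6,6'-linked bis(chromanone γ-lactone), so the last step opens one of two identical lactones.
- C2 and C9 of both halves come from a twofold catalytic asymmetric vinylogous addition of a β-methylbutenolide to a 6,6'-bis(chromone-2-carboxylate); C10 is set by hydrogenation.
- Both pyranone rings come from Claisen condensation of a bis(2-hydroxyacetophenone) with dimethyl oxalate and cyclodehydration.
- The strategy rests on the benzene rings: each has oxygen at C5 and C8a in a 1,3 relation, the acyl-bearing C4a between them, and the C6–C6' biaryl bond ortho to C5–OH. This is the pattern of a vinylketene/siloxyalkyne benzannulation, run here at both ends of a diene bis(diazo ketone) whose central single bond becomes the biaryl bond.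
- Ring order: both benzene rings together, then both pyranone rings together, then the two preformed butenolide rings are attached and saturated.

Key step: step 5

Remark: the biaryl axis carries two ortho hydroxyls and two ortho hydrogens and is taken as freely rotating, so no axial configuration is set.
Remark: for the scandium catalyst in step 9, the ligand antipode that gives the 2S,9R series is the one used.
Remark: the bis(diazo ketone) is nitrogen-rich and should be handled in solution on small scale behind a shield.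

**Route**

Step 1
Reactants: 1 glyoxal; 2 1-(triphenylphosphoranylidene)propan-2-one (2 equiv)
Product: 3 (3E,5E)-octa-3,5-diene-2,7-dione
Conditions: 40% aq. glyoxal, CH2Cl2, rt
Reagents that add atoms: none
Why: Double Wittig olefination of the dialdehyde with a stabilised acyl ylide should give the E,E-dienedione, E geometry being the normal outcome for stabilised ylides.

Step 2
Reactants: 3 (3E,5E)-octa-3,5-diene-2,7-dione
Product: 5 (3E,5E)-1,8-bis(diazo)octa-3,5-diene-2,7-dione, via bis(trifluoroacetyl) tetraketone 4 (not isolated)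
Conditions: LiN(SiMe3)2 (2.2 equiv), THF, −78 °C (ketone added to base); CF3CO2CH2CF3; 5% aq. HCl work-up; then MsN3, Et3N, H2O, MeCN, rt
Reagents that add atoms: methanesulfonyl azide, CS(=O)(=O)N=[N+]=[N-]; 2,2,2-trifluoroethyl trifluoroacetate, O=C(OCC(F)(F)F)C(F)(F)F (its CF3CO group is carried only by intermediate 4)
Why: Detrifluoroacetylative diazo transfer: each kinetic α'-enolate of the enone is C-trifluoroacetylated, and the activated 1,3-diketone takes the diazo group from the sulfonyl azide with loss of the trifluoroacetyl group, a method suited to base-sensitive enones.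

Step 3
Reactants: 6 ethyl pyruvate
Product: 7 ethyl 2-methyl-1,3-dioxolane-2-carboxylate
Conditions: HOCH2CH2OH, p-TsOH·H2O (cat.), toluene, reflux (Dean–Stark)
Reagents that add atoms: ethylene glycol, OCCO
Why: Acid-catalysed ketalisation of the electrophilic α-keto group with azeotropic removal of water.

Step 4
Reactants: 7 ethyl 2-methyl-1,3-dioxolane-2-carboxylate; 8 triisopropylsilyl chloride
Product: 11 2-methyl-2-[(triisopropylsilyloxy)ethynyl]-1,3-dioxolane, via lithium dibromoenolate 9 (not isolated), via lithium ynolate 10 (not isolated)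
Conditions: CH2Br2, lithium 2,2,6,6-tetramethylpiperidide, THF, −78 °C; then n-BuLi, −78 → 25 °C; then 8, −78 → 0 °C
Reagents that add atoms: dibromomethane, BrCBr
Why: Kowalski ester homologation stopped at the ynolate: LiCHBr2 adds to the ester, bromine–lithium exchange on the dibromoenolate gives a carbenoid that rearranges by 1,2-shift of the dioxolanyl group, and the bulky silyl chloride traps the ynolate on oxygen.

Step 5
Reactants: 5 (3E,5E)-1,8-bis(diazo)octa-3,5-diene-2,7-dione; 11 2-methyl-2-[(triisopropylsilyloxy)ethynyl]-1,3-dioxolane (2 equiv incorporated, 3 equiv used)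
Product: 15 3,3'-bis(2-methyl-1,3-dioxolan-2-yl)-4,4'-bis(triisopropylsilyloxy)-[1,1'-biphenyl]-2,2'-diol, via ketene diazo ketone 12 (not isolated), via vinylcyclobutenone 13 (not isolated), via half-annulated diazo ketone 14 (not isolated)
Conditions: hν (medium-pressure Hg lamp, Pyrex filter), degassed ClCH2CH2Cl, 20 °C; then 80 °C
Reagents that add atoms: none
Why: Proposed new method: light expels N2 from one diazo ketone terminus and the neighbouring vinyl carbon migrates (photochemical Wolff rearrangement, forming C7–C8) to give vinylketene 12, whose carbonyl carbon (future C5) is attacked by the ketal-bearing β-carbon of ynol ether 11 (future C4a) while the ketene α-carbon (future C8) bonds to the siloxy carbon (future C8a), giving 4-vinylcyclobutenone 13 by [2+2] cycloaddition. On warming, 13 opens by 4π electrocyclic cleavage to a dienylketene whose central double bond is necessarily Z, and each benzene ring is closed by thermal disrotatory 6π electrocyclisation (C5–C6) and tautomerisation of the cyclohexadienone to the phenol, after which the second terminus of 14, now an ordinary β-aryl vinyl diazo ketone, repeats the sequence. The closest known reaction is the one-directional Danheiser benzannulation of α,β-unsaturated α'-diazo ketones with siloxyalkynes; new here is its use at both ends of one diene so that the central C4–C5 single bond of 5 becomes the C6–C6' biaryl bond. No stereocentre is formed. The step needs one regiochemistry in each ring, and the donor oxygen of 11 secures it by making the β-carbon the nucleophile toward the ketene carbonyl, so that oxygen lands at C8a as the silyl ether, the masked acetyl at C4a and the ketene oxygen at C5 as the free hydroxyl. It also needs ketene 12 not to close on itself, which the E geometry of its central C3=C4 double bond and fast capture by excess 11 should secure.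

Step 6
Reactants: 15 3,3'-bis(2-methyl-1,3-dioxolan-2-yl)-4,4'-bis(triisopropylsilyloxy)-[1,1'-biphenyl]-2,2'-diol
Product: 16 2,2'-bis(benzyloxy)-3,3'-bis(2-methyl-1,3-dioxolan-2-yl)-4,4'-bis(triisopropylsilyloxy)-1,1'-biphenyl
Conditions: BnBr, K2CO3, DMF, 40 °C
Reagents that add atoms: benzyl bromide, BrCc1ccccc1
Why: Williamson etherification of the only free phenols (C5–OH) fixes the difference between the two oxygens of each ring; silyl ethers and ketals are stable to carbonate, and a 1,3 silyl shift between meta oxygens is geometrically not possible.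

Step 7
Reactants: 16 2,2'-bis(benzyloxy)-3,3'-bis(2-methyl-1,3-dioxolan-2-yl)-4,4'-bis(triisopropylsilyloxy)-1,1'-biphenyl
Product: 18 1,1'-[2,2'-bis(benzyloxy)-4,4'-dihydroxy-[1,1'-biphenyl]-3,3'-diyl]di(ethan-1-one), via desilylated bis(ketal) 17 (not isolated)
Conditions: Bu4NF, THF, 0 °C; then 2 M aq. HCl, THF, rt
Reagents that add atoms: water, O
Why: Fluoride cleaves the aryl silyl ethers and aqueous acid hydrolyses the electron-rich aryl ketals (ketal hydrolysis), while the benzyl ethers survive both.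

Step 8
Reactants: 18 1,1'-[2,2'-bis(benzyloxy)-4,4'-dihydroxy-[1,1'-biphenyl]-3,3'-diyl]di(ethan-1-one)
Product: 20 dimethyl 5,5'-bis(benzyloxy)-4,4'-dioxo-4H,4'H-[6,6'-bichromene]-2,2'-dicarboxylate, via bis(diketo ester) 19 (not isolated)
Conditions: (CO2Me)2, NaOMe, MeOH/THF, 65 °C; then HCl in MeOH, 60 °C
Reagents that add atoms: dimethyl oxalate, COC(=O)C(=O)OC
Why: Claisen condensation of each methyl ketone with dimethyl oxalate and acid-catalysed cyclodehydration through the only free phenol (C8a–OH) is the classical chromone-2-carboxylate synthesis, so the ring oxygen can only be O1.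

Step 9
Reactants: 20 dimethyl 5,5'-bis(benzyloxy)-4,4'-dioxo-4H,4'H-[6,6'-bichromene]-2,2'-dicarboxylate; 21 4-methylfuran-2(5H)-one (2 equiv incorporated, excess used)
Product: 22 dimethyl (2S,2'S)-5,5'-bis(benzyloxy)-2,2'-bis[(2R)-3-methyl-5-oxo-2,5-dihydrofuran-2-yl]-4,4'-dioxo-[6,6'-bichromane]-2,2'-dicarboxylate
Conditions: Sc(OTf)3 (10 mol %), chiral N,N'-dioxide ligand [propane-1,3-diyl-bridged bis(N-oxide) of N-(2,6-diisopropylphenyl)piperidine-2-carboxamide] (10 mol %, enantiomer chosen for the configuration of 22), Et3N (20 mol %), 4 Å MS, CH2Cl2, 30 °C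
Reagents that add atoms: none
Why: Catalytic asymmetric direct vinylogous conjugate addition of a butenolide to a 2-ester chromone: the scandium-bound chromone is attacked at C2 by C5 of the furanone dienolate inside the chiral pocket, which should set C2 (S) and C9 (R) in each half, and since the two remote halves react independently catalyst control should favour the C2-symmetric isomer.

Step 10
Reactants: 22 dimethyl (2S,2'S)-5,5'-bis(benzyloxy)-2,2'-bis[(2R)-3-methyl-5-oxo-2,5-dihydrofuran-2-yl]-4,4'-dioxo-[6,6'-bichromane]-2,2'-dicarboxylate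
Product: 23 dimethyl (2S,2'S)-5,5'-dihydroxy-2,2'-bis[(2R,3S)-3-methyl-5-oxooxolan-2-yl]-4,4'-dioxo-[6,6'-bichromane]-2,2'-dicarboxylate
Conditions: H2 (1 atm), 10% Pd/C, EtOAc/MeOH, rt
Reagents that add atoms: none
Why: Heterogeneous hydrogenation should deliver H2 to each butenolide C10=C11 from the face opposite the quaternary chromanone substituent at C9, placing the C10 methyl cis to it (10S), while the same catalyst hydrogenolyses both benzyl ethers and should spare the aryl ketones.

Step 11
Reactants: 23 dimethyl (2S,2'S)-5,5'-dihydroxy-2,2'-bis[(2R,3S)-3-methyl-5-oxooxolan-2-yl]-4,4'-dioxo-[6,6'-bichromane]-2,2'-dicarboxylate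
Product: 24 (3S,4R)-4-hydroxy-4-[(2S,2'S)-5,5'-dihydroxy-2,2'-bis(methoxycarbonyl)-2'-[(2R,3S)-3-methyl-5-oxooxolan-2-yl]-4,4'-dioxo-[6,6'-bichroman]-2-yl]-3-methylbutanoic acid
Conditions: LiOH (3 equiv), THF/H2O, 0 °C; then cold 0.5 M HCl to pH 4, rapid extraction
Reagents that add atoms: lithium hydroxide, [Li+].[OH-]
Why: Saponification by acyl–oxygen cleavage touches no stereocentre, and the unhindered γ-lactone carbonyl should react faster than the methyl esters on quaternary C2; two equivalents of base go to the phenols (which should also damp C3 enolisation) and the third opens about one lactone, so the mono-acid should form beside recoverable 23 and the diacid, which relactonises to 23 in acid.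

**Compound list**

1 | glyoxal | O=CC=O | starting material
2 | 1-(triphenylphosphoranylidene)propan-2-one | CC(=O)C=P(c1ccccc1)(c1ccccc1)c1ccccc1 | starting material
3 | (3E,5E)-octa-3,5-diene-2,7-dione | CC(=O)/C=C/C=C/C(C)=O | intermediate
4 | (5E,7E)-1,1,1,12,12,12-hexafluorododeca-5,7-diene-2,4,9,11-tetrone | FC(F)(F)C(=O)CC(=O)/C=C/C=C/C(=O)CC(=O)C(F)(F)F | intermediate
5 | (3E,5E)-1,8-bis(diazo)octa-3,5-diene-2,7-dione | [N-]=[N+]=CC(=O)/C=C/C=C/C(=O)C=[N+]=[N-] | intermediate
6 | ethyl pyruvate | CCOC(=O)C(C)=O | starting material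
7 | ethyl 2-methyl-1,3-dioxolane-2-carboxylate | CCOC(=O)C1(C)OCCO1 | intermediate
8 | triisopropylsilyl chloride | CC(C)[Si](Cl)(C(C)C)C(C)C | starting material
9 | lithium 2,2-dibromo-1-(2-methyl-1,3-dioxolan-2-yl)ethenolate | CC1(OCCO1)C([O-])=C(Br)Br.[Li+] | intermediate
10 | lithium 2-(2-methyl-1,3-dioxolan-2-yl)ethynolate | CC1(OCCO1)C#C[O-].[Li+] | intermediate
11 | 2-methyl-2-[(triisopropylsilyloxy)ethynyl]-1,3-dioxolane | CC1(C#CO[Si](C(C)C)(C(C)C)C(C)C)OCCO1 | intermediate
12 | (3E,5E)-8-diazoocta-1,3,5-triene-1,7-dione | O=C=C/C=C/C=C/C(=O)C=[N+]=[N-] | intermediate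
13 | 4-[(1E,3E)-6-diazo-5-oxohexa-1,3-dien-1-yl]-2-(2-methyl-1,3-dioxolan-2-yl)-3-(triisopropylsilyloxy)cyclobut-2-en-1-one (C4 unspecified) | CC1(OCCO1)C1=C(O[Si](C(C)C)(C(C)C)C(C)C)C(/C=C/C=C/C(=O)C=[N+]=[N-])C1=O | intermediate
14 | (E)-1-diazo-4-[2-hydroxy-3-(2-methyl-1,3-dioxolan-2-yl)-4-(triisopropylsilyloxy)phenyl]but-3-en-2-one | CC1(OCCO1)c1c(O)c(/C=C/C(=O)C=[N+]=[N-])ccc1O[Si](C(C)C)(C(C)C)C(C)C | intermediate
15 | 3,3'-bis(2-methyl-1,3-dioxolan-2-yl)-4,4'-bis(triisopropylsilyloxy)-[1,1'-biphenyl]-2,2'-diol | CC1(OCCO1)c1c(O)c(ccc1O[Si](C(C)C)(C(C)C)C(C)C)-c1ccc(O[Si](C(C)C)(C(C)C)C(C)C)c(C2(C)OCCO2)c1O | intermediate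
16 | 2,2'-bis(benzyloxy)-3,3'-bis(2-methyl-1,3-dioxolan-2-yl)-4,4'-bis(triisopropylsilyloxy)-1,1'-biphenyl | CC1(OCCO1)c1c(OCc2ccccc2)c(ccc1O[Si](C(C)C)(C(C)C)C(C)C)-c1ccc(O[Si](C(C)C)(C(C)C)C(C)C)c(C2(C)OCCO2)c1OCc1ccccc1 | intermediate
17 | 2,2'-bis(benzyloxy)-3,3'-bis(2-methyl-1,3-dioxolan-2-yl)-[1,1'-biphenyl]-4,4'-diol | CC1(OCCO1)c1c(OCc2ccccc2)c(ccc1O)-c1ccc(O)c(C2(C)OCCO2)c1OCc1ccccc1 | intermediate
18 | 1,1'-[2,2'-bis(benzyloxy)-4,4'-dihydroxy-[1,1'-biphenyl]-3,3'-diyl]di(ethan-1-one) | CC(=O)c1c(OCc2ccccc2)c(ccc1O)-c1ccc(O)c(C(C)=O)c1OCc1ccccc1 | intermediate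
19 | dimethyl 4,4'-[2,2'-bis(benzyloxy)-4,4'-dihydroxy-[1,1'-biphenyl]-3,3'-diyl]bis(2,4-dioxobutanoate) | COC(=O)C(=O)CC(=O)c1c(OCc2ccccc2)c(ccc1O)-c1ccc(O)c(C(=O)CC(=O)C(=O)OC)c1OCc1ccccc1 | intermediate
20 | dimethyl 5,5'-bis(benzyloxy)-4,4'-dioxo-4H,4'H-[6,6'-bichromene]-2,2'-dicarboxylate | COC(=O)c1cc(=O)c2c(OCc3ccccc3)c(ccc2o1)-c1ccc2oc(C(=O)OC)cc(=O)c2c1OCc1ccccc1 | intermediate
21 | 4-methylfuran-2(5H)-one | CC1=CC(=O)OC1 | starting material
22 | dimethyl (2S,2'S)-5,5'-bis(benzyloxy)-2,2'-bis[(2R)-3-methyl-5-oxo-2,5-dihydrofuran-2-yl]-4,4'-dioxo-[6,6'-bichromane]-2,2'-dicarboxylate | O=C1C[C@@](C(=O)OC)([C@@H]2OC(=O)C=C2C)Oc2ccc(c(OCc3ccccc3)c12)-c1ccc2c(c1OCc1ccccc1)C(=O)C[C@@](C(=O)OC)([C@@H]1OC(=O)C=C1C)O2 | intermediate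
23 | dimethyl (2S,2'S)-5,5'-dihydroxy-2,2'-bis[(2R,3S)-3-methyl-5-oxooxolan-2-yl]-4,4'-dioxo-[6,6'-bichromane]-2,2'-dicarboxylate | O=C1C[C@@](C(=O)OC)([C@@H]2OC(=O)C[C@@H]2C)Oc2ccc(c(O)c12)-c1ccc2c(c1O)C(=O)C[C@@](C(=O)OC)([C@@H]1OC(=O)C[C@@H]1C)O2 | intermediate
24 | (3S,4R)-4-hydroxy-4-[(2S,2'S)-5,5'-dihydroxy-2,2'-bis(methoxycarbonyl)-2'-[(2R,3S)-3-methyl-5-oxooxolan-2-yl]-4,4'-dioxo-[6,6'-bichroman]-2-yl]-3-methylbutanoic acid | COC(=O)[C@@]1([C@H](O)[C@@H](C)CC(=O)O)CC(=O)c2c(ccc(-c3ccc4c(c3O)C(=O)C[C@@](C(=O)OC)([C@@H]3OC(=O)C[C@@H]3C)O4)c2O)O1 | target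

**Step count and risks**

Total step count: 11. Longest linear sequence: 9 steps (steps 1, 2, 5, 6, 7, 8, 9, 10, 11; the alkyne branch through steps 3 and 4 is equally long).

Steps most likely to fail:

1. Step 5 (two-directional benzannulation). What may go wrong: photochemical E/Z isomerisation of the diene lets the first ketene cyclise on itself; ketene–diazo or ketene–phenol coupling leads to oligomers; and the [2+2] cycloaddition may be slow at the alkyne carbon carrying the quaternary ketal. The fallback runs the same benzannulation twice in its established one-directional form; it sets out from 3 and returns at 16. One end of 3 is converted by the diazo transfer of step 2 with one equivalent of base into (3E,5E)-1-diazoocta-3,5-diene-2,7-dione F1. Irradiation of F1 with 11 and heating should give (E)-4-[2-hydroxy-3-(2-methyl-1,3-dioxolan-2-yl)-4-(triisopropylsilyloxy)phenyl]but-3-en-2-one F2. Benzylation (BnBr, K2CO3) gives (E)-4-[2-(benzyloxy)-3-(2-methyl-1,3-dioxolan-2-yl)-4-(triisopropylsilyloxy)phenyl]but-3-en-2-one F3. The same diazo transfer on its methyl ketone gives (E)-4-[2-(benzyloxy)-3-(2-methyl-1,3-dioxolan-2-yl)-4-(triisopropylsilyloxy)phenyl]-1-diazobut-3-en-2-one F4, a β-aryl vinyl diazo ketone of the established substrate class. A second benzannulation with 11 gives 2'-(benzyloxy)-3,3'-bis(2-methyl-1,3-dioxolan-2-yl)-4,4'-bis(triisopropylsilyloxy)-[1,1'-biphenyl]-2-ol F5, and benzylation of its remaining phenol gives 16.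

2. Step 9 (twofold asymmetric vinylogous addition). What may go wrong: poor facial selectivity at C2, the wrong relative topicity between C2 and C9, or an incomplete second addition on the dimer. The fallback gives up catalyst control for a silyl-triflate-promoted siloxyfuran addition followed by separation; it sets out from 20 and 21 and returns at 22. Silylation of 21 (Me3SiOTf, Et3N) gives 4-methyl-2-(trimethylsilyloxy)furan F6. Activation of 20 with tert-butyldimethylsilyl triflate as the bis(4-siloxybenzopyrylium) salt and addition of F6 should give the bis(silyl enol ether) dimethyl 5,5'-bis(benzyloxy)-4,4'-bis(tert-butyldimethylsilyloxy)-2,2'-bis(3-methyl-5-oxo-2,5-dihydrofuran-2-yl)-2H,2'H-[6,6'-bichromene]-2,2'-dicarboxylate F7. Acidic work-up gives the stereoisomer mixture dimethyl 5,5'-bis(benzyloxy)-2,2'-bis(3-methyl-5-oxo-2,5-dihydrofuran-2-yl)-4,4'-dioxo-[6,6'-bichromane]-2,2'-dicarboxylate F8. Chromatography on silica and then on a chiral stationary phase isolates the (2S,9R,2'S,9'R) isomer, which is 22.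

3. Step 11 (opening of one lactone). What may go wrong: opening of both lactones or hydrolysis of a methyl ester, base-induced retro-oxa-Michael epimerisation at C2, and relactonisation of the γ-hydroxy acid during acidic work-up. The fallback approaches the mono-acid from the other side; it sets out from 23 and returns at 24. Both lactones are opened with excess LiOH at 0 °C to give, after careful acidification, the bis(hydroxy acid) (3S,3'S,4R,4'R)-4,4'-[(2S,2'S)-5,5'-dihydroxy-2,2'-bis(methoxycarbonyl)-4,4'-dioxo-[6,6'-bichromane]-2,2'-diyl]bis(4-hydroxy-3-methylbutanoic acid) F9. Controlled acid-mediated lactonisation of F9 (dilute AcOH in CH2Cl2, monitored) is stopped when one ring has closed, giving 24; fully closed material is 23 and is recycled.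

**Further compounds**

F1 | step 5 | (3E,5E)-1-diazoocta-3,5-diene-2,7-dione | CC(=O)/C=C/C=C/C(=O)C=[N+]=[N-]
F2 | step 5 | (E)-4-[2-hydroxy-3-(2-methyl-1,3-dioxolan-2-yl)-4-(triisopropylsilyloxy)phenyl]but-3-en-2-one | CC(=O)/C=C/c1ccc(O[Si](C(C)C)(C(C)C)C(C)C)c(C2(C)OCCO2)c1O
F3 | step 5 | (E)-4-[2-(benzyloxy)-3-(2-methyl-1,3-dioxolan-2-yl)-4-(triisopropylsilyloxy)phenyl]but-3-en-2-one | CC(=O)/C=C/c1ccc(O[Si](C(C)C)(C(C)C)C(C)C)c(C2(C)OCCO2)c1OCc1ccccc1
F4 | step 5 | (E)-4-[2-(benzyloxy)-3-(2-methyl-1,3-dioxolan-2-yl)-4-(triisopropylsilyloxy)phenyl]-1-diazobut-3-en-2-one | [N-]=[N+]=CC(=O)/C=C/c1ccc(O[Si](C(C)C)(C(C)C)C(C)C)c(C2(C)OCCO2)c1OCc1ccccc1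
F5 | step 5 | 2'-(benzyloxy)-3,3'-bis(2-methyl-1,3-dioxolan-2-yl)-4,4'-bis(triisopropylsilyloxy)-[1,1'-biphenyl]-2-ol | CC1(OCCO1)c1c(O)c(ccc1O[Si](C(C)C)(C(C)C)C(C)C)-c1ccc(O[Si](C(C)C)(C(C)C)C(C)C)c(C2(C)OCCO2)c1OCc1ccccc1
F6 | step 9 | 4-methyl-2-(trimethylsilyloxy)furan | Cc1coc(O[Si](C)(C)C)c1
F7 | step 9 | dimethyl 5,5'-bis(benzyloxy)-4,4'-bis(tert-butyldimethylsilyloxy)-2,2'-bis(3-methyl-5-oxo-2,5-dihydrofuran-2-yl)-2H,2'H-[6,6'-bichromene]-2,2'-dicarboxylate (stereoisomer mixture) | COC(=O)C1(C2OC(=O)C=C2C)C=C(O[Si](C)(C)C(C)(C)C)c2c(O1)ccc(c2OCc1ccccc1)-c1ccc2OC(C(=O)OC)(C3OC(=O)C=C3C)C=C(O[Si](C)(C)C(C)(C)C)c2c1OCc1ccccc1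
F8 | step 9 | dimethyl 5,5'-bis(benzyloxy)-2,2'-bis(3-methyl-5-oxo-2,5-dihydrofuran-2-yl)-4,4'-dioxo-[6,6'-bichromane]-2,2'-dicarboxylate (stereoisomer mixture) | O=C1CC(C(=O)OC)(C2OC(=O)C=C2C)Oc2ccc(c(OCc3ccccc3)c12)-c1ccc2c(c1OCc1ccccc1)C(=O)CC(C(=O)OC)(C1OC(=O)C=C1C)O2
F9 | step 11 | (3S,3'S,4R,4'R)-4,4'-[(2S,2'S)-5,5'-dihydroxy-2,2'-bis(methoxycarbonyl)-4,4'-dioxo-[6,6'-bichromane]-2,2'-diyl]bis(4-hydroxy-3-methylbutanoic acid) | COC(=O)[C@@]1([C@H](O)[C@@H](C)CC(=O)O)CC(=O)c2c(ccc(-c3ccc4c(c3O)C(=O)C[C@@](C(=O)OC)([C@H](O)[C@@H](C)CC(=O)O)O4)c2O)O1
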